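Ring A, a fully substituted phloroglucinol in which C6 (hydroxyalkenyl chain) and C8 (prenyl) flank O7, is disconnected across C8–C8a and C6–C7. A Danheiser benzannulation joins a 2-alkyl-3-alkoxycyclobutenone that already carries the (R)-configured side chain with a prenyl-substituted siloxyalkyne. One thermal pericyclic cascade closes ring A and fixes the C8/C7/C6/C5 order by connectivity, leaving only O1 unprotected and C4a unsubstituted for the pyranone annulation. The precursor is a four-membered enone with a benzyloxy group at C3 (future O5, later cleaved by chelation to the C4 carbonyl) and the TBS-protected chiral chain at C2, made from prenol by Sharpless epoxidation.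

Key step: step 9

Remark: ketene gas for step 7 is assumed to come from a standard acetone-pyrolysis generator; the C5 oxygen is carried as a benzyl ether and the B-ring phenol as a TIPS ether, so that the end game needs only MgBr2 and fluoride and no protic or strong Lewis acid near the prenyl and allylic-alcohol units.

Step 1
Reactants: 1 prenol (3-methylbut-2-en-1-ol)
Product: 2 (R)-(3,3-dimethyloxiran-2-yl)methanol
Conditions: Ti(OiPr)4 (cat.), D-(−)-diisopropyl tartrate (cat.), t-BuOOH, 4 Å MS, CH2Cl2, −20 °C; non-aqueous work-up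
Reagents that add atoms: tert-butyl hydroperoxide, CC(C)(C)OO
Why: Sharpless asymmetric epoxidation of a primary allylic alcohol, in which the D-(−)-tartrate–titanium catalyst should deliver oxygen to the face that gives the (R)-epoxide and so sets the only stereocentre of the target (C2″).

Step 2
Reactants: 2 (R)-(3,3-dimethyloxiran-2-yl)methanol
Product: 3 [(2R)-3,3-dimethyloxiran-2-yl]methyl trifluoromethanesulfonate
Conditions: Tf2O, 2,6-lutidine, CH2Cl2, −78 °C; used crude at once
Reagents that add atoms: trifluoromethanesulfonic anhydride, O=S(=O)(OS(=O)(=O)C(F)(F)F)C(F)(F)F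
Why: O-sulfonylation of a primary alcohol under buffered low-temperature conditions should leave the acid-sensitive epoxide and its stereocentre untouched.

Step 3
Reactants: 4 benzyl alcohol
Product: 5 benzyl (E)-1,2-dichlorovinyl ether
Conditions: KH, THF, 0 °C; then Cl2C=CHCl, −50 °C → rt
Reagents that add atoms: trichloroethylene, ClC=C(Cl)Cl
Why: Alkoxide-induced dehydrochlorination of trichloroethylene to dichloroacetylene followed by anti addition of the alcohol is the standard dichlorovinyl-ether entry to alkynyl ethers.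

Step 4
Reactants: 5 benzyl (E)-1,2-dichlorovinyl ether; 3 [(2R)-3,3-dimethyloxiran-2-yl]methyl trifluoromethanesulfonate
Product: 7 (2R)-2-[3-(benzyloxy)prop-2-yn-1-yl]-3,3-dimethyloxirane, via lithium benzyloxyacetylide 6 (not isolated)
Conditions: n-BuLi (2.2 equiv), THF, −78 → −40 °C; then 3, DMPU, −78 → 0 °C
Reagents that add atoms: none
Why: Elimination and Cl–Li exchange convert the dichlorovinyl ether into the lithium alkoxyacetylide, which should alkylate by SN2 at the primary triflate (acetylide alkylation) faster than it opens the epoxide, so C2 is not touched.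

Step 5
Reactants: 7 (2R)-2-[3-(benzyloxy)prop-2-yn-1-yl]-3,3-dimethyloxirane
Product: 8 (3R)-6-(benzyloxy)-2-methylhex-1-en-5-yn-3-ol
Conditions: Et2AlCl, LiTMP (gives Et2Al-TMP), toluene, 0 °C; Rochelle-salt work-up
Reagents that add atoms: none
Why: Aluminium-amide isomerisation of a trisubstituted epoxide to an allylic alcohol proceeds by syn β-elimination of a methyl hydrogen with cleavage of the tertiary C–O bond only, so the C–O bond at the stereocentre is retained.

Step 6
Reactants: 8 (3R)-6-(benzyloxy)-2-methylhex-1-en-5-yn-3-ol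
Product: 9 {[(3R)-6-(benzyloxy)-2-methylhex-1-en-5-yn-3-yl]oxy}(tert-butyl)dimethylsilane
Conditions: TBSCl, imidazole, DMF, rt
Reagents that add atoms: tert-butyldimethylsilyl chloride, CC(C)(C)[Si](C)(C)Cl
Why: Silyl ether formation under basic conditions is compatible with the acid-labile alkynyl ether and blocks the hydroxyl against acylation by ketene.

Step 7
Reactants: 9 {[(3R)-6-(benzyloxy)-2-methylhex-1-en-5-yn-3-yl]oxy}(tert-butyl)dimethylsilane
Product: 10 3-(benzyloxy)-2-[(2R)-2-(tert-butyldimethylsilyloxy)-3-methylbut-3-en-1-yl]cyclobut-2-en-1-one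
Conditions: ketene (gas), CH2Cl2, 0 °C → rt
Reagents that add atoms: ketene, C=C=O
Why: Polar [2+2] cycloaddition of ketene with an electron-rich alkynyl ether joins the ketene carbonyl carbon to the alkyl-bearing alkyne carbon and gives the 3-alkoxy-2-alkylcyclobutenone, while the unactivated alkenes do not react with ketene.

Step 8
Reactants: 11 ethyl 4-methylpent-3-enoate
Product: 14 triisopropyl[(5-methylhex-4-en-1-yn-1-yl)oxy]silane, via dibromoketone lithium enolate 12 (not isolated), via lithium ynolate 13 (not isolated)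
Conditions: CH2Br2, LiTMP, THF, −78 °C; LiHMDS; n-BuLi, −78 → 20 °C; then TIPSCl, 0 °C
Reagents that add atoms: dibromomethane, BrCBr; triisopropylsilyl chloride, CC(C)[Si](Cl)(C(C)C)C(C)C
Why: Kowalski ester homologation, in which LiCHBr2 adds to the ester faster than it enolises it, the bromo-lithio enolate rearranges by 1,2-shift to the ynolate, and the bulky silyl chloride silylates on oxygen.

Step 9
Reactants: 10 3-(benzyloxy)-2-[(2R)-2-(tert-butyldimethylsilyloxy)-3-methylbut-3-en-1-yl]cyclobut-2-en-1-one; 14 triisopropyl[(5-methylhex-4-en-1-yn-1-yl)oxy]silane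
Product: 19 5-(benzyloxy)-4-[(2R)-2-(tert-butyldimethylsilyloxy)-3-methylbut-3-en-1-yl]-2-(3-methylbut-2-en-1-yl)-3-(triisopropylsilyloxy)phenol, via vinylketene 15 (not isolated), via vinylcyclobutenone 16 (not isolated), via dienylketene 17 (not isolated), via cyclohexadienone 18 (not isolated)
Conditions: 14 (1.5 equiv), degassed toluene, 110 °C, sealed tube
Reagents that add atoms: none
Why: Danheiser benzannulation (cyclobutenone–siloxyalkyne aromatic annulation), a cascade of four pericyclic events: thermal 4π electrocyclic opening of 10 gives vinylketene 15, its C=C=O unit adds [2+2] to the siloxyalkyne to give vinylcyclobutenone 16, 4π opening of 16 gives dienylketene 17, and 6π electrocyclisation then tautomerisation of dienone 18 gives the phenol. Ring A is closed by the 6π (disrotatory) electrocyclisation that joins the ketene carbon (C8a) to the terminal methylene (C4a), after the [2+2] step has made the C8–C8a and C6–C7 bonds. The only selectivity needed is regiochemical and is set by the polarity of the ketene–ynol ether addition: the nucleophilic, prenyl-bearing alkyne carbon bonds to the electrophilic ketene carbon, so prenyl ends ortho to the new hydroxyl, the siloxy carbon next, the chiral chain para and the benzyloxy group meta. No stereocentre is created; the quaternary centre of 16 is lost on ring opening and the C2″ centre is remote from the reacting π system. The medium is neutral and free of metals, so both alkenes, the silyl ethers and the benzyl ether should survive.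

Step 10
Reactants: 19 5-(benzyloxy)-4-[(2R)-2-(tert-butyldimethylsilyloxy)-3-methylbut-3-en-1-yl]-2-(3-methylbut-2-en-1-yl)-3-(triisopropylsilyloxy)phenol
Product: 20 6-(benzyloxy)-5-[(2R)-2-(tert-butyldimethylsilyloxy)-3-methylbut-3-en-1-yl]-2-hydroxy-3-(3-methylbut-2-en-1-yl)-4-(triisopropylsilyloxy)benzaldehyde
Conditions: MgCl2, Et3N, (CH2O)n, MeCN, reflux
Reagents that add atoms: paraformaldehyde (as formaldehyde), C=O
Why: Casnati–Skattebøl ortho-formylation, in which the magnesium phenoxide directs formaldehyde to the only free ring position (C4a) and a second formaldehyde oxidises the hydroxymethyl intermediate by hydride transfer under basic, acid-free conditions.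

Step 11
Reactants: 21 4-hydroxybenzaldehyde
Product: 22 4-(triisopropylsilyloxy)benzaldehyde
Conditions: TIPSCl, imidazole, DMF, rt
Reagents that add atoms: triisopropylsilyl chloride, CC(C)[Si](Cl)(C(C)C)C(C)C
Why: Phenol silylation gives a base-stable aryl TIPS ether that can later be removed with fluoride together with the other silyl groups.

Step 12
Reactants: 22 4-(triisopropylsilyloxy)benzaldehyde
Product: 23 [4-(triisopropylsilyloxy)phenyl]methanol
Conditions: NaBH4, MeOH, 0 °C
Reagents that add atoms: none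
Why: Borohydride reduction of an aryl aldehyde to the benzylic alcohol is chemoselective in the presence of the aryl silyl ether.

Step 13
Reactants: 23 [4-(triisopropylsilyloxy)phenyl]methanol
Product: 24 [4-(chloromethyl)phenoxy]triisopropylsilane
Conditions: SOCl2, pyridine, CH2Cl2, 0 °C
Reagents that add atoms: thionyl chloride, O=S(Cl)Cl
Why: Deoxychlorination of an electron-rich benzylic alcohol with thionyl chloride, buffered by pyridine so that the aryl silyl ether is not exposed to free HCl.

Step 14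
Reactants: 20 6-(benzyloxy)-5-[(2R)-2-(tert-butyldimethylsilyloxy)-3-methylbut-3-en-1-yl]-2-hydroxy-3-(3-methylbut-2-en-1-yl)-4-(triisopropylsilyloxy)benzaldehyde; 24 [4-(chloromethyl)phenoxy]triisopropylsilane
Product: 26 1-{6-(benzyloxy)-5-[(2R)-2-(tert-butyldimethylsilyloxy)-3-methylbut-3-en-1-yl]-2-hydroxy-3-(3-methylbut-2-en-1-yl)-4-(triisopropylsilyloxy)phenyl}-2-[4-(triisopropylsilyloxy)phenyl]ethan-1-ol (both carbinol epimers), via 4-(triisopropylsilyloxy)benzylmagnesium chloride 25 (not isolated)
Conditions: Mg, Et2O, 0 °C → rt (gives 25); then 20, THF, −78 → 0 °C (2.5 equiv of 25); pH 7 buffer work-up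
Reagents that add atoms: none
Why: Grignard addition to the aldehyde after the first equivalent has deprotonated the phenol; the new carbinol centre is formed without control and is erased in the next step.

Step 15
Reactants: 26 the benzylic alcohol from step 14
Product: 27 1-{6-(benzyloxy)-5-[(2R)-2-(tert-butyldimethylsilyloxy)-3-methylbut-3-en-1-yl]-2-hydroxy-3-(3-methylbut-2-en-1-yl)-4-(triisopropylsilyloxy)phenyl}-2-[4-(triisopropylsilyloxy)phenyl]ethan-1-one
Conditions: activated MnO2 (excess), CH2Cl2, rt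
Reagents that add atoms: none
Why: Manganese dioxide oxidation of a benzylic alcohol to the aryl ketone is heterogeneous and neutral and should spare the alkenes, the silyl ethers and the hydrogen-bonded phenol.

Step 16
Reactants: 27 the 2-hydroxydeoxybenzoin from step 15
Product: 29 5-(benzyloxy)-6-[(2R)-2-(tert-butyldimethylsilyloxy)-3-methylbut-3-en-1-yl]-8-(3-methylbut-2-en-1-yl)-7-(triisopropylsilyloxy)-3-[4-(triisopropylsilyloxy)phenyl]-4H-chromen-4-one, via enaminone 28 (not isolated)
Conditions: Me2NCH(OMe)2, toluene, 80 °C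
Reagents that add atoms: N,N-dimethylformamide dimethyl acetal, COC(OC)N(C)C
Why: Condensation of the activated methylene with the formamide acetal gives an enaminone that the ortho phenol closes by addition–elimination with loss of dimethylamine, the standard deoxybenzoin route to isoflavones, and O1 is the only free phenol so ring C can form in one direction only.

Step 17
Reactants: 29 the fully protected isoflavone from step 16
Product: 30 6-[(2R)-2-(tert-butyldimethylsilyloxy)-3-methylbut-3-en-1-yl]-5-hydroxy-8-(3-methylbut-2-en-1-yl)-7-(triisopropylsilyloxy)-3-[4-(triisopropylsilyloxy)phenyl]-4H-chromen-4-one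
Conditions: MgBr2·OEt2, toluene/Et2O, 70 °C
Reagents that add atoms: none
Why: Chelation-assisted debenzylation, in which magnesium bound between the C4 carbonyl and O5 activates only the peri benzyl ether toward bromide attack at the benzylic carbon, under conditions too mild to ionise the alkenes or the allylic silyl ether.

Step 18
Reactants: 30 the 5-hydroxy isoflavone from step 17
Product: 31 5,7-dihydroxy-6-[(2R)-2-hydroxy-3-methylbut-3-en-1-yl]-3-(4-hydroxyphenyl)-8-(3-methylbut-2-en-1-yl)-4H-chromen-4-one (CNP0105386.1)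
Conditions: TBAF, AcOH, THF, 0 °C → rt
Reagents that add atoms: none
Why: Fluoride-mediated desilylation removes both aryl TIPS ethers and the secondary TBS ether in one operation, with acetic acid buffering the phenoxides so that the chromone is not opened by base.

Compound list
1 | prenol (3-methylbut-2-en-1-ol) | CC(C)=CCO | starting material
2 | (R)-(3,3-dimethyloxiran-2-yl)methanol | OC[C@H]1OC1(C)C | intermediate
3 | [(2R)-3,3-dimethyloxiran-2-yl]methyl trifluoromethanesulfonate | O=S(=O)(OC[C@H]1OC1(C)C)C(F)(F)F | intermediate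
4 | benzyl alcohol | OCc1ccccc1 | starting material
5 | benzyl (E)-1,2-dichlorovinyl ether | Cl/C=C(/Cl)OCc1ccccc1 | intermediate
6 | lithium benzyloxyacetylide | [Li]C#COCc1ccccc1 | intermediate (not isolated)
7 | (2R)-2-[3-(benzyloxy)prop-2-yn-1-yl]-3,3-dimethyloxirane | c1ccccc1COC#CC[C@H]1OC1(C)C | intermediate
8 | (3R)-6-(benzyloxy)-2-methylhex-1-en-5-yn-3-ol | C=C(C)[C@H](O)CC#COCc1ccccc1 | intermediate
9 | {[(3R)-6-(benzyloxy)-2-methylhex-1-en-5-yn-3-yl]oxy}(tert-butyl)dimethylsilane | C=C(C)[C@H](O[Si](C)(C)C(C)(C)C)CC#COCc1ccccc1 | intermediate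
10 | 3-(benzyloxy)-2-[(2R)-2-(tert-butyldimethylsilyloxy)-3-methylbut-3-en-1-yl]cyclobut-2-en-1-one | C=C(C)[C@H](O[Si](C)(C)C(C)(C)C)CC1=C(OCc2ccccc2)CC1=O | intermediate (key-step precursor)
11 | ethyl 4-methylpent-3-enoate | CCOC(=O)CC=C(C)C | starting material
12 | lithium 1,1-dibromo-5-methylhexa-1,4-dien-2-olate (dibromoketone enolate) | [Li]OC(=C(Br)Br)CC=C(C)C | intermediate (not isolated)
13 | lithium 5-methylhex-4-en-1-yn-1-olate (ynolate) | [Li]OC#CCC=C(C)C | intermediate (not isolated)
14 | triisopropyl[(5-methylhex-4-en-1-yn-1-yl)oxy]silane | CC(C)=CCC#CO[Si](C(C)C)(C(C)C)C(C)C | intermediate (key-step precursor)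
15 | 3-(benzyloxy)-2-[(2R)-2-(tert-butyldimethylsilyloxy)-3-methylbut-3-en-1-yl]buta-1,3-dien-1-one (vinylketene) | C=C(C)[C@H](O[Si](C)(C)C(C)(C)C)CC(=C=O)C(=C)OCc1ccccc1 | intermediate (not isolated)
16 | 4-[1-(benzyloxy)ethenyl]-4-[(2R)-2-(tert-butyldimethylsilyloxy)-3-methylbut-3-en-1-yl]-2-(3-methylbut-2-en-1-yl)-3-(triisopropylsilyloxy)cyclobut-2-en-1-one (both C4 epimers) | C=C(C)[C@H](O[Si](C)(C)C(C)(C)C)CC1(C(=C)OCc2ccccc2)C(=O)C(CC=C(C)C)=C1O[Si](C(C)C)(C(C)C)C(C)C | intermediate (not isolated)
17 | (3E)-5-(benzyloxy)-4-[(2R)-2-(tert-butyldimethylsilyloxy)-3-methylbut-3-en-1-yl]-2-(3-methylbut-2-en-1-yl)-3-(triisopropylsilyloxy)hexa-1,3,5-trien-1-one (dienylketene) | C=C(OCc1ccccc1)/C(C[C@@H](O[Si](C)(C)C(C)(C)C)C(C)=C)=C(/O[Si](C(C)C)(C(C)C)C(C)C)C(CC=C(C)C)=C=O | intermediate (not isolated)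
18 | 5-(benzyloxy)-4-[(2R)-2-(tert-butyldimethylsilyloxy)-3-methylbut-3-en-1-yl]-2-(3-methylbut-2-en-1-yl)-3-(triisopropylsilyloxy)cyclohexa-2,4-dien-1-one | C=C(C)[C@H](O[Si](C)(C)C(C)(C)C)CC1=C(OCc2ccccc2)CC(=O)C(CC=C(C)C)=C1O[Si](C(C)C)(C(C)C)C(C)C | intermediate (not isolated)
19 | 5-(benzyloxy)-4-[(2R)-2-(tert-butyldimethylsilyloxy)-3-methylbut-3-en-1-yl]-2-(3-methylbut-2-en-1-yl)-3-(triisopropylsilyloxy)phenol | C=C(C)[C@H](O[Si](C)(C)C(C)(C)C)Cc1c(OCc2ccccc2)cc(O)c(CC=C(C)C)c1O[Si](C(C)C)(C(C)C)C(C)C | intermediate (key-step product)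
20 | 6-(benzyloxy)-5-[(2R)-2-(tert-butyldimethylsilyloxy)-3-methylbut-3-en-1-yl]-2-hydroxy-3-(3-methylbut-2-en-1-yl)-4-(triisopropylsilyloxy)benzaldehyde | C=C(C)[C@H](O[Si](C)(C)C(C)(C)C)Cc1c(OCc2ccccc2)c(C=O)c(O)c(CC=C(C)C)c1O[Si](C(C)C)(C(C)C)C(C)C | intermediate
21 | 4-hydroxybenzaldehyde | O=Cc1ccc(O)cc1 | starting material
22 | 4-(triisopropylsilyloxy)benzaldehyde | O=Cc1ccc(O[Si](C(C)C)(C(C)C)C(C)C)cc1 | intermediate
23 | [4-(triisopropylsilyloxy)phenyl]methanol | OCc1ccc(O[Si](C(C)C)(C(C)C)C(C)C)cc1 | intermediate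
24 | [4-(chloromethyl)phenoxy]triisopropylsilane | ClCc1ccc(O[Si](C(C)C)(C(C)C)C(C)C)cc1 | intermediate
25 | 4-(triisopropylsilyloxy)benzylmagnesium chloride | Cl[Mg]Cc1ccc(O[Si](C(C)C)(C(C)C)C(C)C)cc1 | intermediate (not isolated)
26 | 1-{6-(benzyloxy)-5-[(2R)-2-(tert-butyldimethylsilyloxy)-3-methylbut-3-en-1-yl]-2-hydroxy-3-(3-methylbut-2-en-1-yl)-4-(triisopropylsilyloxy)phenyl}-2-[4-(triisopropylsilyloxy)phenyl]ethan-1-ol (both carbinol epimers) | C=C(C)[C@H](O[Si](C)(C)C(C)(C)C)Cc1c(OCc2ccccc2)c(C(O)Cc2ccc(O[Si](C(C)C)(C(C)C)C(C)C)cc2)c(O)c(CC=C(C)C)c1O[Si](C(C)C)(C(C)C)C(C)C | intermediate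
27 | 1-{6-(benzyloxy)-5-[(2R)-2-(tert-butyldimethylsilyloxy)-3-methylbut-3-en-1-yl]-2-hydroxy-3-(3-methylbut-2-en-1-yl)-4-(triisopropylsilyloxy)phenyl}-2-[4-(triisopropylsilyloxy)phenyl]ethan-1-one | C=C(C)[C@H](O[Si](C)(C)C(C)(C)C)Cc1c(OCc2ccccc2)c(C(=O)Cc2ccc(O[Si](C(C)C)(C(C)C)C(C)C)cc2)c(O)c(CC=C(C)C)c1O[Si](C(C)C)(C(C)C)C(C)C | intermediate
28 | 3-(dimethylamino)-1-{6-(benzyloxy)-5-[(2R)-2-(tert-butyldimethylsilyloxy)-3-methylbut-3-en-1-yl]-2-hydroxy-3-(3-methylbut-2-en-1-yl)-4-(triisopropylsilyloxy)phenyl}-2-[4-(triisopropylsilyloxy)phenyl]prop-2-en-1-one (enaminone, alkene geometry not defined) | C=C(C)[C@H](O[Si](C)(C)C(C)(C)C)Cc1c(OCc2ccccc2)c(C(=O)C(=CN(C)C)c2ccc(O[Si](C(C)C)(C(C)C)C(C)C)cc2)c(O)c(CC=C(C)C)c1O[Si](C(C)C)(C(C)C)C(C)C | intermediate (not isolated)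
29 | 5-(benzyloxy)-6-[(2R)-2-(tert-butyldimethylsilyloxy)-3-methylbut-3-en-1-yl]-8-(3-methylbut-2-en-1-yl)-7-(triisopropylsilyloxy)-3-[4-(triisopropylsilyloxy)phenyl]-4H-chromen-4-one | C=C(C)[C@H](O[Si](C)(C)C(C)(C)C)Cc1c(O[Si](C(C)C)(C(C)C)C(C)C)c(CC=C(C)C)c2occ(-c3ccc(O[Si](C(C)C)(C(C)C)C(C)C)cc3)c(=O)c2c1OCc4ccccc4 | intermediate
30 | 6-[(2R)-2-(tert-butyldimethylsilyloxy)-3-methylbut-3-en-1-yl]-5-hydroxy-8-(3-methylbut-2-en-1-yl)-7-(triisopropylsilyloxy)-3-[4-(triisopropylsilyloxy)phenyl]-4H-chromen-4-one | C=C(C)[C@H](O[Si](C)(C)C(C)(C)C)Cc1c(O[Si](C(C)C)(C(C)C)C(C)C)c(CC=C(C)C)c2occ(-c3ccc(O[Si](C(C)C)(C(C)C)C(C)C)cc3)c(=O)c2c1O | intermediate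
31 | 5,7-dihydroxy-6-[(2R)-2-hydroxy-3-methylbut-3-en-1-yl]-3-(4-hydroxyphenyl)-8-(3-methylbut-2-en-1-yl)-4H-chromen-4-one (CNP0105386.1) | C=C(C)[C@H](O)Cc1c(O)c(CC=C(C)C)c2occ(-c3ccc(O)cc3)c(=O)c2c1O | target

Total step count: 18. Longest linear sequence: 13 steps (1, 2, 4, 5, 6, 7, 9, 10, 14, 15, 16, 17, 18; from prenol 1 to target 31).

Steps most likely to fail

Step 9. The electrocyclic opening of the donor-stabilised (vinylogous ester) cyclobutenone may be slow compared with thermal decay of the siloxyalkyne, and the phenol product may be acylated by ketene intermediates at the temperature required. The fallback sets out from 10 and 14 and comes back to the route at 19. It divides the cascade and makes the vinylketene with light instead of heat: irradiation of 10 (300 nm, CH2Cl2, 0–20 °C) in the presence of 14 should open the ring photochemically to vinylketene 15, which is trapped at once in the polar ketene–siloxyalkyne [2+2] addition. The resulting vinylcyclobutenone 16 would be isolated and then warmed gently (toluene, 60–80 °C) in a separate operation to run the 4π/6π sequence to 19, so that neither the siloxyalkyne nor the phenol is ever exposed to 110 °C together with a ketene. This is the same pair of partners with a different way of generating the reactive intermediate, not a different disconnection. It makes no compound outside the list (F0).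

Step 5. The aluminium amide may deprotonate the propargylic CH2 and open the epoxide in the wrong direction to an enyne, or the Lewis-acidic reagent may degrade the alkynyl ether. The fallback sets out from 2 and comes back at 9, so that the epoxide is isomerised before any alkynyl ether is present. Hydroxyl-directed rearrangement of 2 with Ti(OiPr)4 (CH2Cl2, rt) should give (2S)-3-methylbut-3-ene-1,2-diol F1 (same spatial arrangement; the descriptor changes only through CIP priorities). Bis-silylation (TBSCl, imidazole, DMF) would give (2S)-1,2-bis(tert-butyldimethylsilyloxy)-3-methylbut-3-ene F2. Selective cleavage of the primary silyl ether (HF·pyridine, pyridine/THF, 0 °C) would give (2S)-2-(tert-butyldimethylsilyloxy)-3-methylbut-3-en-1-ol F3, and Tf2O/2,6-lutidine (CH2Cl2, −78 °C) its triflate, (2S)-2-(tert-butyldimethylsilyloxy)-3-methylbut-3-en-1-yl trifluoromethanesulfonate F4. Alkylation of lithium benzyloxyacetylide 6 (from 5, as in step 4) with F4 in THF/DMPU would give 9 directly.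

Step 15. The o-hydroxybenzylic alcohol may dehydrate through an o-quinone methide, or the oxidant may attack the electron-rich phenol instead of the carbinol. The fallback sets out from 20 and comes back at 27, and masks the phenol before the carbinol is made. O-Allylation of 20 (allyl bromide, K2CO3, DMF) would give 2-(allyloxy)-6-(benzyloxy)-5-[(2R)-2-(tert-butyldimethylsilyloxy)-3-methylbut-3-en-1-yl]-3-(3-methylbut-2-en-1-yl)-4-(triisopropylsilyloxy)benzaldehyde F5. Addition of Grignard reagent 25 (1.3 equiv, THF, −78 °C) would give the O-allyl carbinol F6, and Dess–Martin periodinane/NaHCO3 (CH2Cl2, 0 °C) the O-allyl ketone F7. Pd(PPh3)4/morpholine (THF, rt) would then remove the allyl group to give 27 without touching the prenyl, isopropenyl or silyl groups.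

Further compounds
F0 | step 9 | none | none
F1 | step 5 | (2S)-3-methylbut-3-ene-1,2-diol | C=C(C)[C@H](O)CO
F2 | step 5 | (2S)-1,2-bis(tert-butyldimethylsilyloxy)-3-methylbut-3-ene | C=C(C)[C@H](O[Si](C)(C)C(C)(C)C)CO[Si](C)(C)C(C)(C)C
F3 | step 5 | (2S)-2-(tert-butyldimethylsilyloxy)-3-methylbut-3-en-1-ol | C=C(C)[C@H](O[Si](C)(C)C(C)(C)C)CO
F4 | step 5 | (2S)-2-(tert-butyldimethylsilyloxy)-3-methylbut-3-en-1-yl trifluoromethanesulfonate | C=C(C)[C@H](O[Si](C)(C)C(C)(C)C)COS(=O)(=O)C(F)(F)F
F5 | step 15 | 2-(allyloxy)-6-(benzyloxy)-5-[(2R)-2-(tert-butyldimethylsilyloxy)-3-methylbut-3-en-1-yl]-3-(3-methylbut-2-en-1-yl)-4-(triisopropylsilyloxy)benzaldehyde | C=C(C)[C@H](O[Si](C)(C)C(C)(C)C)Cc1c(OCc2ccccc2)c(C=O)c(OCC=C)c(CC=C(C)C)c1O[Si](C(C)C)(C(C)C)C(C)C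
F6 | step 15 | 1-{2-(allyloxy)-6-(benzyloxy)-5-[(2R)-2-(tert-butyldimethylsilyloxy)-3-methylbut-3-en-1-yl]-3-(3-methylbut-2-en-1-yl)-4-(triisopropylsilyloxy)phenyl}-2-[4-(triisopropylsilyloxy)phenyl]ethan-1-ol (both carbinol epimers) | C=C(C)[C@H](O[Si](C)(C)C(C)(C)C)Cc1c(OCc2ccccc2)c(C(O)Cc2ccc(O[Si](C(C)C)(C(C)C)C(C)C)cc2)c(OCC=C)c(CC=C(C)C)c1O[Si](C(C)C)(C(C)C)C(C)C
F7 | step 15 | 1-{2-(allyloxy)-6-(benzyloxy)-5-[(2R)-2-(tert-butyldimethylsilyloxy)-3-methylbut-3-en-1-yl]-3-(3-methylbut-2-en-1-yl)-4-(triisopropylsilyloxy)phenyl}-2-[4-(triisopropylsilyloxy)phenyl]ethan-1-one | C=C(C)[C@H](O[Si](C)(C)C(C)(C)C)Cc1c(OCc2ccccc2)c(C(=O)Cc2ccc(O[Si](C(C)C)(C(C)C)C(C)C)cc2)c(OCC=C)c(CC=C(C)C)c1O[Si](C(C)C)(C(C)C)C(C)C
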